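The numbers of this flask come from no measurement.

Start from 8.3: in north, at the charged added ligand, that is the ratio of idle complex to free catalyst once the ligand step has settled. Ask whether it settles inside the run.

in all of them: free catalyst 18 mol%; added ligand 17 mM

| charge | substrate | reagent | time | remark |
|---|---|---|---|---|
| north-east | 32 mM (fed, over 64.0 s) | 2.00 equiv | 80 s | a stirred flask in which substrate is dosed at a steady rate over 64.0 s without added volume, worked up at 80 s |
| north | 32 mM | 2.00 equiv | 80 s | everything together in a closed stirred flask, run for 80 s |
| south | 32 mM | 2.00 equiv |  | one stirred flow tank at steady state, fed with the mixture as stated, mean residence time 80 s |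
| north-west | 32 mM | 2.00 equiv (fed, over 64.0 s) | 80 s | a stirred flask in which reagent is dosed at a steady rate over 64.0 s without added volume, worked up at 80 s |

    reagent + free catalyst → catalyst intermediate A (k1 = 4.96 M⁻¹ s⁻¹)
    substrate + catalyst intermediate A → catalyst intermediate B (k2 = 1.79 M⁻¹ s⁻¹)
    catalyst intermediate B → released group + catalyst intermediate C (k3 = 10.4 s⁻¹)
    catalyst intermediate C → free catalyst + target (k4 = 0.596 s⁻¹)
    free catalyst + added ligand ⇌ idle complex (K5 = 490 M⁻¹, k5 = 3.70 M⁻¹ s⁻¹)

- order of the set-ups by the amount of target at the outlet or at the end, in percent of the substrate put in, highest first (north-east / north / south / north-west)
- amount of target at the outlet or at the end, in percent of the substrate put in, north-east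
- amount of target at the outlet or at the end, in percent of the substrate put in, north
- amount of target at the outlet or at the end, in percent of the substrate put in, south
- amount of target at the outlet or at the end, in percent of the substrate put in, north-west

- the stated concentrations are those of everything mixed, before any reaction; amounts are the same in each set-up
- the feed brings no volume worth counting
- run time (north-east): 80 s

Reckon north by hand, holding substrate, reagent and added ligand at their full charges in the balance of the catalyst.

1. Balance the round. Per unit of catalyst intermediate A, the resting state of the round, the substrate step keeps 0.180 of free catalyst, 0.00551 of catalyst intermediate B and 0.0961 of catalyst intermediate C standing. The working catalyst therefore sums to 1.28 units.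

2. Way one: take the ligand step as settled. Idle complex is then 1.50 units, which gives it a settled share of 54.0% of the catalyst and leaves catalyst intermediate A 35.9%. Substrate falls pseudo-first-order at 0.0103 s⁻¹ times the share of catalyst intermediate A, so 80 s gives 25.6% of target.

3. Way two: run the clock. Working catalyst is captured at 0.00885 s⁻¹, and idle complex is released at 0.00755 s⁻¹. Capture over the sum of these returns the same settled share, which is the same algebra and no check. The new number is the lock time, 61.0 s: one over capture plus release, the time scale on which idle complex nears its settled share.

4. Start idle complex at none. The reckoning puts it at 39.4% of the catalyst at the end of north and at 23.9% on average over the run. Substrate then gives 38.7% of target.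

5. The ways part: way two gives more than way one. Way one cheats by booking the settled share from the first second, yet the lock time is shorter than the run and 26.9% of the approach is still open at the end. Commit to 38.7% for north. Stop there: the tank and the dosed flasks are not reckoned here.

The forecast says north > south > north-east > north-west. It gives north-east 26.5% (22% to 31%), north 37% (32% to 41%), south 30% (26% to 34%) and north-west 21% (17% to 26%). It puts north-west last since free catalyst “gets locked up by the ligand”. Its north lies below my figure, and my figure falls inside its range.

The flask gives north > south > north-east > north-west: north-east 26.2%, north 36.6%, south 30.1%, north-west 18.5%. In north, idle complex reads 37.2% of the catalyst charged at 80.0 s, against 39.4% from the lock time. Now take north-west left until 5.0 min, where substrate reads 30.3%, reagent 60.5% and added ligand 85.6% of their charges. These fractions give 0.0902 of free catalyst per unit of catalyst intermediate A, 1.12 units of working catalyst, a lock time of 84.2 s and a settled share of 36.4%. Idle complex there reads 42.6%, above that share, down from 55.8% at 80.0 s, with target at 69.5%.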